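## Retrosynthetic overview

1. Target ⇒ cut the ester C–O bond between the primary alcohol of the lactone diacid core and C1 of (R)-malic acid. Forward: regioselective alcoholysis of O-trifluoroacetyl-(R)-malic anhydride.
2. Core ⇒ its di-tert-butyl ester/TBS ether ⇒ cut the lactone C2–O bond and the neighbouring C–H back to an acyclic (Z)-tetrasubstituted maleate carrying a 2-carboxyethyl arm. Forward: catalytic asymmetric syn hydro-acyloxylation; the γ-lactone is the only ring, and it is closed here with both core stereocentres.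
3. Maleate acid ⇒ allyl maleate (hydroboration–oxidation, then alcohol → acid) ⇒ one-pot syn-carbocupration/allylation of di-tert-butyl acetylenedicarboxylate with the Grignard reagent of TBS-protected 10-bromodecanol and allyl bromide.

Assumption: read from the SMILES, all three stereocentres are (R) (D-malate 1-ester of the ω-hydroxylated enantiomer of spiculisporic acid); the sense of induction in the new step 5 is a prediction, and the quinine-derived pseudo-enantiomer of the catalyst is the switch if it proves opposite.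

## Route

Step 1
Reactants: 1 10-bromodecan-1-ol
Product: 2 (10-bromodecyloxy)(tert-butyl)dimethylsilane
Conditions: TBSCl (1.1 equiv), imidazole (1.5 equiv), CH2Cl2, 0 °C → rt
Reagents that add atoms: tert-butyldimethylsilyl chloride (TBSCl), CC(C)(C)[Si](C)(C)Cl
Why: Imidazole-promoted O-silylation of a primary alcohol masks the hydroxyl for the Grignard chemistry and gives an ether that later falls off in the same acid step as the tert-butyl esters.

Step 2
Reactants: 2 (10-bromodecyloxy)(tert-butyl)dimethylsilane; 3 di-tert-butyl but-2-ynedioate; 4 allyl bromide (3-bromoprop-1-ene)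
Product: 8 di-tert-butyl (2Z)-2-[10-(tert-butyldimethylsilyloxy)decyl]-3-(prop-2-en-1-yl)but-2-enedioate, via Grignard reagent 5 (not isolated), via alkylcopper 6 (not isolated), via vinylcopper adduct 7 (not isolated)
Conditions: Mg, THF, 40 °C; CuBr·SMe2 (1.0 equiv), THF/Me2S, −40 °C; 3, −78 °C, 1 h; then 4 (3 equiv), HMPA, −78 → 0 °C
Reagents that add atoms: none
Why: syn-Carbocupration of the acetylenic diester places the alkyl group and copper cis (both esters cis), and allylation of the alkenylcopper with retention gives the tetrasubstituted (Z)-maleate in one pot.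

Step 3
Reactants: 8 di-tert-butyl (2Z)-2-[10-(tert-butyldimethylsilyloxy)decyl]-3-(prop-2-en-1-yl)but-2-enedioate
Product: 10 di-tert-butyl (2Z)-2-[10-(tert-butyldimethylsilyloxy)decyl]-3-(3-hydroxypropyl)but-2-enedioate, via B-alkyl-9-BBN borane 9 (not isolated)
Conditions: 9-BBN (1.3 equiv), THF, 0 °C → rt; then NaBO3·4H2O, THF/H2O, rt
Reagents that add atoms: sodium perborate (NaBO3·4H2O, source of the hydroxyl oxygen), [Na+].[Na+].O[B-]1(O)OO[B-](O)(O)OO1
Why: Hydroboration–oxidation with bulky 9-BBN is anti-Markovnikov and selective for the monosubstituted alkene over the tetrasubstituted electron-poor maleate, and perborate is mild enough for the tert-butyl esters and the silyl ether.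

Step 4
Reactants: 10 di-tert-butyl (2Z)-2-[10-(tert-butyldimethylsilyloxy)decyl]-3-(3-hydroxypropyl)but-2-enedioate
Product: 12 (4Z)-4,5-bis(tert-butoxycarbonyl)-15-[(tert-butyldimethylsilyl)oxy]pentadec-4-enoic acid, via aldehyde 11 (not isolated)
Conditions: TEMPO (0.2 equiv), PhI(OAc)2 (2.5 equiv), MeCN/H2O 1:1, rt
Reagents that add atoms: water, O
Why: The oxoammonium oxidation (TEMPO/PhI(OAc)2) takes the primary alcohol through the aldehyde hydrate to the acid without touching the alkene, the tert-butyl esters or the silyl ether.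

Step 5
Reactants: 12 (4Z)-4,5-bis(tert-butoxycarbonyl)-15-[(tert-butyldimethylsilyl)oxy]pentadec-4-enoic acid
Product: 14 tert-butyl (2R)-2-[(2R)-1-tert-butoxy-12-[(tert-butyldimethylsilyl)oxy]-1-oxododecan-2-yl]-5-oxooxolane-2-carboxylate, via ester enolate 13 (not isolated)
Conditions: bifunctional squaramide catalyst (10 mol %; 3-{[3,5-bis(trifluoromethyl)phenyl]amino}-4-[(9-deoxy-epi-quinidin-9-yl)amino]cyclobut-3-ene-1,2-dione), toluene (0.05 M), 4 Å MS, 25 °C, 24–72 h
Reagents that add atoms: none
Why: Proposed new method: catalytic enantioselective syn hydro-acyloxylation (intramolecular oxa-Michael addition/protonation) of a tetrasubstituted maleate, in which the quinuclidine nitrogen deprotonates the acid, the squaramide N–H pair binds and polarises the C5 ester, the carboxylate closes 5-exo-trig on C4 (the β-carbon of the C5 ester) to make the quaternary C–O bond, and the quinuclidinium on that same face C-protonates the ion-paired enolate 13 before C4–C5 rotation, so that O and H add suprafacially to the (Z)-alkene and give the (2R, side-chain R) lactone; the neutral γ-lactone is the expected thermodynamic sink (as in the acid-mediated lactonisation of alkylidenesuccinic half-esters to paraconic acids) and the acid-free product releases the catalyst; closest known reaction type: amine/squaramide- or thiourea-catalysed intramolecular oxa-Michael lactonisation of carboxylic acids onto enones, and amine-catalysed conjugate addition–enantioselective protonation, neither shown for a tetrasubstituted diester acceptor nor for a fully substituted C–O centre with a vicinal protonation centre.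

Step 6
Reactants: 14 tert-butyl (2R)-2-[(2R)-1-tert-butoxy-12-[(tert-butyldimethylsilyl)oxy]-1-oxododecan-2-yl]-5-oxooxolane-2-carboxylate
Product: 15 (2R)-2-[(1R)-1-carboxy-11-hydroxyundecyl]-5-oxooxolane-2-carboxylic acid
Conditions: TFA/CH2Cl2/H2O (10:10:1), rt; evaporate; MeCN/H2O, rt; recrystallise
Reagents that add atoms: none
Why: Acidolysis (alkyl–oxygen cleavage through the tert-butyl cation) frees both carboxyls and also cleaves the primary silyl ether, the base-free medium excludes α-epimerisation and retro-oxa-Michael opening, and recrystallisation of the diacid can upgrade ee and dr.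

Step 7
Reactants: 15 (2R)-2-[(1R)-1-carboxy-11-hydroxyundecyl]-5-oxooxolane-2-carboxylic acid; 16 (R)-malic acid
Product: 19 (2R)-2-[(1R)-1-carboxy-11-{[(2R)-3-carboxy-2-hydroxypropanoyl]oxy}undecyl]-5-oxooxolane-2-carboxylic acid, via O-trifluoroacetylmalic anhydride 17 (not isolated), via O-trifluoroacetyl ester 18 (not isolated)
Conditions: 16, (CF3CO)2O, 0 °C → rt, evaporate; then 15 (1 equiv per 3 equiv of 17), THF, 0 °C → rt; then THF/H2O 1:1, rt; C18 chromatography
Reagents that add atoms: none
Why: In this regioselective anhydride alcoholysis the primary alcohol attacks the carbonyl next to the electron-withdrawing trifluoroacetoxy group to give the 1-ester, free carboxylic acids are tolerated (the product itself carries one), the labile trifluoroacetate hydrolyses in the aqueous hold, and the malate stereocentre comes unchanged from the chiral pool.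

## Compound list

1 | 10-bromodecan-1-ol | OCCCCCCCCCCBr | starting material
2 | (10-bromodecyloxy)(tert-butyl)dimethylsilane | CC(C)(C)[Si](C)(C)OCCCCCCCCCCBr | intermediate
3 | di-tert-butyl but-2-ynedioate (di-tert-butyl acetylenedicarboxylate) | CC(C)(C)OC(=O)C#CC(=O)OC(C)(C)C | starting material
4 | allyl bromide (3-bromoprop-1-ene) | C=CCBr | starting material
5 | [10-(tert-butyldimethylsilyloxy)decyl]magnesium bromide, Grignard reagent formed in the flask | CC(C)(C)[Si](C)(C)OCCCCCCCCCC[Mg]Br | intermediate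
6 | [10-(tert-butyldimethylsilyloxy)decyl]copper (monovalent copper, MgBr2/Me2S-complexed), formed in the flask | CC(C)(C)[Si](C)(C)OCCCCCCCCCC[Cu] | intermediate
7 | di-tert-butyl (2E)-2-cuprio-3-[10-(tert-butyldimethylsilyloxy)decyl]but-2-enedioate, vinylcopper adduct (monovalent copper) with the two ester groups cis, formed in the flask | CC(C)(C)OC(=O)/C(CCCCCCCCCCO[Si](C)(C)C(C)(C)C)=C(/[Cu])C(=O)OC(C)(C)C | intermediate
8 | di-tert-butyl (2Z)-2-[10-(tert-butyldimethylsilyloxy)decyl]-3-(prop-2-en-1-yl)but-2-enedioate | CC(C)(C)OC(=O)/C(CCCCCCCCCCO[Si](C)(C)C(C)(C)C)=C(/CC=C)C(=O)OC(C)(C)C | intermediate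
9 | di-tert-butyl (2Z)-2-[3-(9-borabicyclo[3.3.1]nonan-9-yl)propyl]-3-[10-(tert-butyldimethylsilyloxy)decyl]but-2-enedioate, formed in the flask | CC(C)(C)OC(=O)/C(CCCCCCCCCCO[Si](C)(C)C(C)(C)C)=C(/CCCB1C2CCCC1CCC2)C(=O)OC(C)(C)C | intermediate
10 | di-tert-butyl (2Z)-2-[10-(tert-butyldimethylsilyloxy)decyl]-3-(3-hydroxypropyl)but-2-enedioate | CC(C)(C)OC(=O)/C(CCCCCCCCCCO[Si](C)(C)C(C)(C)C)=C(/CCCO)C(=O)OC(C)(C)C | intermediate
11 | di-tert-butyl (2Z)-2-[10-(tert-butyldimethylsilyloxy)decyl]-3-(3-oxopropyl)but-2-enedioate, aldehyde formed in the flask | CC(C)(C)OC(=O)/C(CCCCCCCCCCO[Si](C)(C)C(C)(C)C)=C(/CCC=O)C(=O)OC(C)(C)C | intermediate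
12 | (4Z)-4,5-bis(tert-butoxycarbonyl)-15-[(tert-butyldimethylsilyl)oxy]pentadec-4-enoic acid | CC(C)(C)OC(=O)/C(CCCCCCCCCCO[Si](C)(C)C(C)(C)C)=C(/CCC(=O)O)C(=O)OC(C)(C)C | intermediate
13 | tert-butyl ester enolate of 14, (2R)-lactone already closed, enolate geometry undefined, ion-paired with the protonated catalyst, formed in the flask | CC(C)(C)[Si](C)(C)OCCCCCCCCCCC(=C([O-])OC(C)(C)C)[C@@]1(C(=O)OC(C)(C)C)CCC(=O)O1 | intermediate
14 | tert-butyl (2R)-2-[(2R)-1-tert-butoxy-12-[(tert-butyldimethylsilyl)oxy]-1-oxododecan-2-yl]-5-oxooxolane-2-carboxylate | CC(C)(C)[Si](C)(C)OCCCCCCCCCC[C@@H](C(=O)OC(C)(C)C)[C@@]1(C(=O)OC(C)(C)C)CCC(=O)O1 | intermediate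
15 | (2R)-2-[(1R)-1-carboxy-11-hydroxyundecyl]-5-oxooxolane-2-carboxylic acid | OCCCCCCCCCC[C@@H](C(=O)O)[C@@]1(C(=O)O)CCC(=O)O1 | intermediate
16 | (R)-malic acid (D-malic acid) | OC(=O)C[C@@H](O)C(=O)O | starting material
17 | (3R)-2,5-dioxooxolan-3-yl 2,2,2-trifluoroacetate (O-trifluoroacetyl-(R)-malic anhydride), formed in the flask | O=C1C[C@@H](OC(=O)C(F)(F)F)C(=O)O1 | intermediate
18 | (2R)-2-[(1R)-1-carboxy-11-{[(2R)-3-carboxy-2-(2,2,2-trifluoroacetoxy)propanoyl]oxy}undecyl]-5-oxooxolane-2-carboxylic acid, formed in the flask | OC(=O)C[C@@H](OC(=O)C(F)(F)F)C(=O)OCCCCCCCCCC[C@@H](C(=O)O)[C@@]1(C(=O)O)CCC(=O)O1 | intermediate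
19 | (2R)-2-[(1R)-1-carboxy-11-{[(2R)-3-carboxy-2-hydroxypropanoyl]oxy}undecyl]-5-oxooxolane-2-carboxylic acid | O=C(O)C[C@@H](O)C(=O)OCCCCCCCCCC[C@@H](C(=O)O)[C@@]1(C(=O)O)CCC(=O)O1 | target

## Step count and risks

Total steps: 7. Longest linear sequence: 7 (1 → 2 → 8 → 10 → 12 → 14 → 15 → 19).

**Step 5 (the proposed new lactonisation).** The tetrasubstituted di-tert-butyl maleate may be too hindered for a carboxylate nucleophile. The addition is reversible, which can erode ee/dr or isomerise the alkene. The protonation may not be syn, the absolute sense may be opposite to the prediction, and 6-endo closure on C5 is conceivable.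

The fallback uses known chemistry, sets out from 2 and comes back at 15. Bromide 2 alkylates the lithium enolate of S-tert-butyl thioacetate (LDA, THF/DMPU) to give S-tert-butyl 12-[(tert-butyldimethylsilyl)oxy]dodecanethioate F1. LDA/TMSCl in THF converts it into the silyl ketene thioacetal (1Z)-1-(tert-butylsulfanyl)-12-[(tert-butyldimethylsilyl)oxy]-1-[(trimethylsilyl)oxy]dodec-1-ene F2. A syn-selective Mukaiyama aldol addition of F2 to commercial dimethyl 2-oxoglutarate follows, catalysed by Cu(OTf)2 with the tert-butyl-bis(oxazoline) ligand enantiomer that delivers the (R)-carbinol (expected to be the (R,R)-ligand by analogy with pyruvate aldols; chelated α-keto ester). It gives dimethyl (2R)-2-[(2R)-1-(tert-butylsulfanyl)-12-[(tert-butyldimethylsilyl)oxy]-1-oxododecan-2-yl]-2-[(trimethylsilyl)oxy]pentanedioate F3. Brief 1 M HCl/THF removes the trimethylsilyl group and closes the lactone to methyl (2R)-2-[(2R)-1-(tert-butylsulfanyl)-12-[(tert-butyldimethylsilyl)oxy]-1-oxododecan-2-yl]-5-oxooxolane-2-carboxylate F4. LiOH in THF/H2O followed by HCl to pH 1 hydrolyses the thioester, the methyl ester and the silyl ether and relactonises to 15.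

**Step 2 (carbocupration/allylation).** The ester-stabilised vinylcopper 7 is a weak nucleophile and can isomerise through a copper allenoate on warming, giving low yield or Z/E mixtures.

The fallback sets out from 7 (generated from 2 and 3 exactly as in step 2) and comes back at 12. Quenching 7 with I2 at −78 °C gives di-tert-butyl (2E)-2-[10-(tert-butyldimethylsilyloxy)decyl]-3-iodobut-2-enedioate F5 (ester groups cis). Negishi coupling of F5 with commercial (3-ethoxy-3-oxopropyl)zinc bromide (Pd(OAc)2/SPhos, THF, rt) proceeds with retention and gives 3,4-di-tert-butyl 1-ethyl (3Z)-14-[(tert-butyldimethylsilyl)oxy]tetradec-3-ene-1,3,4-tricarboxylate F6. Selective saponification of the unhindered ethyl ester (LiOH, 1.1 equiv, THF/H2O, 0 °C) gives 12, which also bypasses steps 3 and 4.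

**Step 7 (malate esterification on the unprotected diacid).** Trifluoroacetyl transfer to the alcohol, attack at the C4 carbonyl of 17, or mixed anhydrides at the core carboxyls could lower yield and regiopurity, and the polar triacid is hard to purify.

The fallback sets out from 14 and comes back at 19. HF·pyridine in THF removes only the silyl group to give tert-butyl (2R)-2-[(2R)-1-tert-butoxy-12-hydroxy-1-oxododecan-2-yl]-5-oxooxolane-2-carboxylate F7. Separately, commercial (R)-aspartic acid 4-tert-butyl ester is diazotised with retention (NaNO2, aq AcOH, 0 °C) to (2R)-4-tert-butoxy-2-hydroxy-4-oxobutanoic acid F8, in which only the C1 carboxyl is free. Mitsunobu esterification of F7 with F8 (PPh3, DIAD, THF, 0 °C; the C–O bond forms by displacement at the primary carbon) gives tert-butyl (2R)-2-[(2R)-1-tert-butoxy-12-{[(2R)-4-tert-butoxy-2-hydroxy-4-oxobutanoyl]oxy}-1-oxododecan-2-yl]-5-oxooxolane-2-carboxylate F9. TFA/CH2Cl2 then removes the three tert-butyl esters to give 19.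

Further compounds

F1 | step 5 | S-tert-butyl 12-[(tert-butyldimethylsilyl)oxy]dodecanethioate | CC(C)(C)SC(=O)CCCCCCCCCCCO[Si](C)(C)C(C)(C)C
F2 | step 5 | (1Z)-1-(tert-butylsulfanyl)-12-[(tert-butyldimethylsilyl)oxy]-1-[(trimethylsilyl)oxy]dodec-1-ene | CC(C)(C)S/C(O[Si](C)(C)C)=C\CCCCCCCCCCO[Si](C)(C)C(C)(C)C
F3 | step 5 | dimethyl (2R)-2-[(2R)-1-(tert-butylsulfanyl)-12-[(tert-butyldimethylsilyl)oxy]-1-oxododecan-2-yl]-2-[(trimethylsilyl)oxy]pentanedioate | CC(C)(C)[Si](C)(C)OCCCCCCCCCC[C@@H](C(=O)SC(C)(C)C)[C@@](O[Si](C)(C)C)(C(=O)OC)CCC(=O)OC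
F4 | step 5 | methyl (2R)-2-[(2R)-1-(tert-butylsulfanyl)-12-[(tert-butyldimethylsilyl)oxy]-1-oxododecan-2-yl]-5-oxooxolane-2-carboxylate | CC(C)(C)[Si](C)(C)OCCCCCCCCCC[C@@H](C(=O)SC(C)(C)C)[C@@]1(C(=O)OC)CCC(=O)O1
F5 | step 2 | di-tert-butyl (2E)-2-[10-(tert-butyldimethylsilyloxy)decyl]-3-iodobut-2-enedioate (ester groups cis) | CC(C)(C)OC(=O)/C(CCCCCCCCCCO[Si](C)(C)C(C)(C)C)=C(/I)C(=O)OC(C)(C)C
F6 | step 2 | 3,4-di-tert-butyl 1-ethyl (3Z)-14-[(tert-butyldimethylsilyl)oxy]tetradec-3-ene-1,3,4-tricarboxylate | CC(C)(C)OC(=O)/C(CCCCCCCCCCO[Si](C)(C)C(C)(C)C)=C(/CCC(=O)OCC)C(=O)OC(C)(C)C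
F7 | step 7 | tert-butyl (2R)-2-[(2R)-1-tert-butoxy-12-hydroxy-1-oxododecan-2-yl]-5-oxooxolane-2-carboxylate | OCCCCCCCCCC[C@@H](C(=O)OC(C)(C)C)[C@@]1(C(=O)OC(C)(C)C)CCC(=O)O1
F8 | step 7 | (2R)-4-tert-butoxy-2-hydroxy-4-oxobutanoic acid | CC(C)(C)OC(=O)C[C@@H](O)C(=O)O
F9 | step 7 | tert-butyl (2R)-2-[(2R)-1-tert-butoxy-12-{[(2R)-4-tert-butoxy-2-hydroxy-4-oxobutanoyl]oxy}-1-oxododecan-2-yl]-5-oxooxolane-2-carboxylate | CC(C)(C)OC(=O)C[C@@H](O)C(=O)OCCCCCCCCCC[C@@H](C(=O)OC(C)(C)C)[C@@]1(C(=O)OC(C)(C)C)CCC(=O)O1
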